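## Retrosynthetic overview

1. The target is an achiral linear pentamer, A–CH2–B–CH2–B–CH2–B–CH2–A (A = butyrylfilicinic acid ring, B = phlorobutyrophenone ring). Cutting both inner B–CH2–B bonds gives the central ring B as a twofold o-quinone methide (from its bis-Mannich base) plus two A–CH2–B dimers (norflavaspidic acid BB).
2. Cutting A–CH2–B in the dimer gives the methylene trione of ring A (from its Mannich base) and the ring B monomer as carbon nucleophile.
3. The ring A monomer is the ring B monomer after dearomative gem-C-dimethylation, the laboratory counterpart of two S-adenosylmethionine methyl transfers.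
4. The ring B monomer comes from C6→C1 Claisen closure of the butyryl-primed linear tetraketide ester. This ester is unmasked in the flask from its pyrone, which is made from triacetic acid lactone dianion and methyl butyrate.
5. Ring order: all five carbocycles are made first, as one monomer, by that single polyketide cyclisation. Two copies are then dearomatised. The four CH2 bridges (outer pair, then inner pair) close no further ring.

Assumption: the SMILES has no stereocentre and no stereodefined double bond, so the target is achiral and needs no stereocontrol; the enol pattern drawn is one of several rapidly interconverting tautomers.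

## Route

Step 1
Reactants: 1 triacetic acid lactone (4-hydroxy-6-methyl-2H-pyran-2-one, 2.0 equiv); 2 methyl butyrate (1.0 equiv)
Product: 5 phlorobutyrophenone [1-(2,4,6-trihydroxyphenyl)butan-1-one], via tetraketide pyrone 3 (not isolated), via methyl 3,5,7-trioxodecanoate 4 (not isolated)
Conditions: LiN(iPr)2 (4.1 equiv), THF, −78 → −20 °C; 2, −78 → 0 °C; then MeOH, Mg(OMe)2 (6 equiv), THF distilled off, reflux, 16 h; 2 M HCl
Reagents that add atoms: none
Why: Claisen C-acylation of the pyrone dianion at its 6-CH2 terminus (the second equivalent of dianion deprotonates the acidic product) puts the butyryl starter on a triketide as the polyketide synthase does, methoxide then opens the lactone to the Mg-chelated ester 4 (its OMe comes from the medium and leaves again), and because all three ketones are masked as chelated enolates C6 attacks the only free electrophile, the C1 ester, in a biomimetic intramolecular Claisen (Dieckmann-type) cyclisation driven by irreversible aromatisation to the phenolate; no stereocentre is created.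

Step 2
Reactants: 5 phlorobutyrophenone
Product: 7 butyrylfilicinic acid (2-butanoyl-3,5-dihydroxy-4,4-dimethylcyclohexa-2,5-dien-1-one), via 3-methylphlorobutyrophenone 6 (not isolated)
Conditions: NaOMe (4.0 equiv), MeI (2.2 equiv), MeOH, 0 °C → rt, 16 h; 1 M HCl
Reagents that add atoms: iodomethane, CI
Why: Dearomative double C-alkylation (SN2) of the phloroglucinolate in a protic solvent, in which the methyl-bearing ring carbon of 6 is the most electron-rich site and takes the second methyl group, while the product is a strong vinylogous acid whose delocalised anion is a poor nucleophile, so that further methylation is slow; the new quaternary carbon carries two identical methyl groups and is not a stereocentre.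

Step 3
Reactants: 7 butyrylfilicinic acid (1.0 equiv); 5 phlorobutyrophenone (3.0 equiv, excess recovered)
Product: 10 norflavaspidic acid BB (A–CH2–B dimer with one free aromatic CH on ring B), via Mannich base 8 (not isolated), via methylene trione 9 (not isolated)
Conditions: 7, Me2NCH2NMe2 (1.0 equiv), MeCN, 0 °C → rt, 1 h, volatiles stripped; then 5, AcOH (3 equiv), MeCN, 45 °C, 6 h; 1 M HCl wash
Reagents that add atoms: bis(dimethylamino)methane, CN(C)CN(C)C
Why: The acidic enol 7 ionises the aminal and is aminomethylated at its only free ring carbon (Mannich reaction), the zwitterionic 8 loses Me2NH (E1cB) to give the quinone-methide-type methylene trione 9, and 9 is captured by 5 in a Friedel–Crafts-type Michael addition, with albaspidin formation prevented by storing all of 7 as 8 before 5 is added and double capping suppressed by the excess of 5; no stereocentre is created.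

Step 4
Reactants: 5 phlorobutyrophenone (1.0 equiv); 10 norflavaspidic acid BB (2.1 equiv)
Product: 15 target pentamer A–CH2–B–CH2–B–CH2–B–CH2–A (CNP0188003.0), via bis-Mannich base 11 (not isolated), via first quinone methide 12 (not isolated), via trimer Mannich base 13 (not isolated), via second quinone methide 14 (not isolated)
Conditions: 5, Me2NCH2NMe2 (2.0 equiv), 1,4-dioxane, rt, 2 h, volatiles stripped; then 10, AcOH (5 equiv), 1,4-dioxane, 70 °C, Ar, 8 h; 1 M HCl wash; Sephadex LH-20
Reagents that add atoms: bis(dimethylamino)methane, CN(C)CN(C)C
Why: A double Mannich reaction fills both free ring carbons of 5 so that the central ring can act only as an electrophile, each ammonium-phenolate arm then loses Me2NH to give an o-quinone methide (the electrophile presumed for methylene-bridge formation in the ferns), and each o-quinone methide is captured in a Friedel–Crafts-type Michael addition by the single free ring carbon of 10, which can act only as a nucleophile, so that the only doubly coupled product is the pentamer, while the AcOH buffer binds the released amine and slows retro-Michael scrambling; no stereocentre is created.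

## Compound list

1 | triacetic acid lactone (4-hydroxy-6-methyl-2H-pyran-2-one) | CC1=CC(O)=CC(=O)O1 | starting material
2 | methyl butyrate | CCCC(=O)OC | starting material
3 | 4-hydroxy-6-(2-oxopentyl)-2H-pyran-2-one (tetraketide pyrone, not isolated) | CCCC(=O)CC1=CC(O)=CC(=O)O1 | intermediate
4 | methyl 3,5,7-trioxodecanoate (present as its Mg chelate, not isolated) | CCCC(=O)CC(=O)CC(=O)CC(=O)OC | intermediate
5 | phlorobutyrophenone, 1-(2,4,6-trihydroxyphenyl)butan-1-one | CCCC(=O)c1c(O)cc(O)cc1O | intermediate
6 | 3-methylphlorobutyrophenone, 1-(2,4,6-trihydroxy-3-methylphenyl)butan-1-one (not isolated) | CCCC(=O)c1c(O)cc(O)c(C)c1O | intermediate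
7 | butyrylfilicinic acid, 2-butanoyl-3,5-dihydroxy-4,4-dimethylcyclohexa-2,5-dien-1-one | CCCC(=O)C1=C(O)C(C)(C)C(O)=CC1=O | intermediate
8 | 2-butanoyl-6-[(dimethylamino)methyl]-3,5-dihydroxy-4,4-dimethylcyclohexa-2,5-dien-1-one (Mannich base of 7, not isolated) | CCCC(=O)C1=C(O)C(C)(C)C(O)=C(CN(C)C)C1=O | intermediate
9 | 2-butanoyl-3-hydroxy-4,4-dimethyl-6-methylidenecyclohex-2-ene-1,5-dione (methylene trione, not isolated) | CCCC(=O)C1=C(O)C(C)(C)C(=O)C(=C)C1=O | intermediate
10 | norflavaspidic acid BB (ring carbon 6 of 7 joined through CH2 to ring carbon 3 of 5) | CCCC(=O)C1=C(O)C(C)(C)C(O)=C(Cc2c(O)cc(O)c(C(=O)CCC)c2O)C1=O | intermediate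
11 | 1-{3,5-bis[(dimethylamino)methyl]-2,4,6-trihydroxyphenyl}butan-1-one (bis-Mannich base of 5, not isolated) | CCCC(=O)c1c(O)c(CN(C)C)c(O)c(CN(C)C)c1O | intermediate
12 | o-quinone methide from 11 by loss of one Me2NH, second CH2NMe2 arm intact (not isolated) | C=C1C(=O)C(CN(C)C)=C(O)C(C(=O)CCC)=C1O | intermediate
13 | A–CH2–B–CH2–B trimer whose last ring B still carries CH2NMe2 (not isolated) | CCCC(=O)C1=C(O)C(C)(C)C(O)=C(Cc2c(O)c(Cc3c(O)c(CN(C)C)c(O)c(C(=O)CCC)c3O)c(O)c(C(=O)CCC)c2O)C1=O | intermediate
14 | o-quinone methide from 13 by loss of Me2NH (not isolated) | CCCC(=O)C1=C(O)C(C)(C)C(O)=C(Cc2c(O)c(CC3=C(O)C(C(=O)CCC)=C(O)C(=C)C3=O)c(O)c(C(=O)CCC)c2O)C1=O | intermediate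
15 | CNP0188003.0, all-butyryl pentamer A–CH2–B–CH2–B–CH2–B–CH2–A, C58H68O20, achiral | CCCC(=O)C1=C(O)C(C)(C)C(O)=C(Cc2c(O)c(Cc3c(O)c(Cc4c(O)c(CC5=C(O)C(C)(C)C(O)=C(C(=O)CCC)C5=O)c(O)c(C(=O)CCC)c4O)c(O)c(C(=O)CCC)c3O)c(O)c(C(=O)CCC)c2O)C1=O | target

## Step count and risks

Total step count: 4.
Longest linear sequence: 4 steps (1 → 5 → 7 → 10 → 15).

**Step 1 (highest risk).** The enolisable ester can protonate the dianion instead of acylating it. The chelated tetraketide 4 can also close the other way, by C2→C7 aldol, to a 6-propylresorcylate. The fallback sets out from 1 and comes back at 5, and it uncouples ring closure from acylation.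
- 1 is O-methylated (Me2SO4, K2CO3, acetone, reflux) to 4-methoxy-6-methyl-2H-pyran-2-one F1.
- NaOMe in MeOH at 185 °C in a sealed vessel opens the lactone. It re-closes by the only cyclisation open to a triketide, the C6→C1 Claisen, to give 5-methoxyresorcinol F2.
- 48% aq HBr in AcOH at reflux gives phloroglucinol F3.
- Friedel–Crafts C-acylation (butyryl chloride, AlCl3, CH2Cl2/PhNO2, 0 °C → rt) gives 5.
- The ring is still made by a polyketide Claisen closure, but no aldol mode exists and no enolisable ester meets a carbanion.

**Step 4.** At 70 °C the finished bridges can scramble by retro-Michael cleavage, and the second coupling on the bulky 13 can stall. The fallback sets out from 5 and comes back at 15, and it builds the bridges from the inside out.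
- 11 is generated from 5 in the same way but is heated with a sixfold excess of 5 in place of 10.
- This gives the methylene-bridged phlorobutyrophenone trimer F4 (B–CH2–B–CH2–B), and the excess 5 is recovered.
- The two terminal free ring carbons of F4 are then capped at 40 °C with Mannich base 8 (2.1 equiv, made from 7 as in step 3) to give 15.
- The hot, slow o-quinone methide coupling is thus done on simple monomers. The last bonds are made under milder conditions with the far more reactive, non-aromatic methylene trione 9.

**Step 3.** 10 can be capped a second time to give the A–CH2–B–CH2–A trimer. Iminium transfer from 8 to 5 can also release free 7, which would give the A–CH2–A dimer. The fallback sets out from 7 and comes back at 10, and it uses thermodynamic methylene transfer instead of kinetic capture.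
- 7 is condensed with 37% aq CH2O (0.5 equiv) in 1% aq KOH at rt to give crystalline albaspidin BB F5 (A–CH2–A).
- F5 is then warmed with 5 (5 equiv) in 0.2 M aq Na2CO3 under N2 at 50 °C.
- In this rottlerone-type change, retro-Michael cleavage releases 9 and the anion of 7, and the excess of 5 captures 9 to give 10.
- The released 7 is recycled.

## Further compounds

F1 | step 1 | 4-methoxy-6-methyl-2H-pyran-2-one | CC1=CC(OC)=CC(=O)O1
F2 | step 1 | 5-methoxyresorcinol (5-methoxybenzene-1,3-diol) | COc1cc(O)cc(O)c1
F3 | step 1 | phloroglucinol (benzene-1,3,5-triol) | Oc1cc(O)cc(O)c1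
F4 | step 4 | methylene-bridged phlorobutyrophenone trimer (B–CH2–B–CH2–B) | CCCC(=O)c1c(O)cc(O)c(Cc2c(O)c(Cc3c(O)cc(O)c(C(=O)CCC)c3O)c(O)c(C(=O)CCC)c2O)c1O
F5 | step 3 | albaspidin BB (A–CH2–A) | CCCC(=O)C1=C(O)C(C)(C)C(O)=C(CC2=C(O)C(C)(C)C(O)=C(C(=O)CCC)C2=O)C1=O
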